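After 2.0 h, the flask had to be read for product and idle complex together, and I first asked which given numbers had to be known well.

| setting | north-west | north | south-east | flask |
|---|---|---|---|---|
| starting material | 0.050 M | 0.050 M | 0.050 M | 0.050 M |
| gas phase | 11 mM (held) | 11 mM (held) | 11 mM (held) | 11 mM (held) |
| protic impurity | 7 mM | 11 mM | 5 mM | 5.00 mM |
| free catalyst | 0.2 mol% | 0.2 mol% | 0.4 mol% | 0.2 mol% |
| stray impurity | 20 µM | 20 µM | 20 µM | 20 µM |
| remark | run made earlier | run made earlier | run made earlier |  |
| time |  |  |  | 2.0 h |

| run | time / min | product / % | idle complex / % | starting material / % |
|---|---|---|---|---|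
| north-west | 10.0 | 4 | 0 | 90 |
| north-west | 15.0 | 7 | 0 | 86 |
| north-west | 20.0 | 8 | 1 | 81 |
| north-west | 30.0 | 16 | 2 | 74 |
| north-west | 50.0 | 22 | 0 | 69 |
| north-west | 80.0 | 31 | 4 | 55 |
| north-west | 120 | 39 | 0 | 44 |
| north | 15.0 | 9 | 3 | 79 |
| north | 30.0 | 12 | 5 | 71 |
| north | 50.0 | 16 | 0 | 59 |
| north | 60.0 | 20 | 0 | 58 |
| north | 80.0 | 26 | 3 | 53 |
| north | 90.0 | 28 | 0 | 47 |
| north | 120 | 40 | 2 | 39 |
| south-east | 10.0 | 5 | 0 | 88 |
| south-east | 30.0 | 24 | 1 | 67 |
| south-east | 60.0 | 42 | 0 | 47 |
| south-east | 80.0 | 53 | 0 | 39 |
| south-east | 120 | 64 | 4 | 22 |

(each reading ± 2 percentage points)

- product is meant together with its idle complex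
- the analysis behind the earlier runs scatters by 2 percentage points, standard deviation
- at the start none of the gas phase is in solution

* how much product and idle complex together there is at 2.0 h, in percent of the starting material charged
* concentration of dissolved gas in solution at 1.0 h, in percent of saturation
* the change that raises the amount of product and idle complex together at 2.0 h, in percent of the starting material charged most ("none" if none brings more than 2 percentage points) (spring / dawn / noon / none)
* amount of product and idle complex together at 2.0 h, in percent of the starting material charged, after spring

- spring: doubling the saturation concentration of gas phase, all else as stated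
- dawn: doubling the transfer coefficient of the gas phase, all else as stated
- noon: doubling the amount of free catalyst, all else as stated

The protic impurity needed little care. At 120 min, product read 39% with 7 mM and 40% with 11 mM, a gap inside the scatter of 2 percentage points. I simply set aside 10.0% of the starting material for it. The gas needed no number of its own, since every run held it at 11 mM. The catalyst mattered, and the stray impurity came with it.

Working catalyst, W, came to 80.0 µM in the flask and 180 µM in the south-east run. W is the catalyst charged minus the stray impurity charged, one lost for one. I took product as pseudo-first-order in starting material, with a rate proportional to W.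

A cheap road followed from one south-east row, read at the asked time. Its 64% of product and 4% of idle complex gave an exponent of 1.41. Scaled by W, the flask's exponent was 0.626, so I expected 41.9%. Ignoring the stray impurity would have given 45.5%.

The forecast said 43%, a little above my figure. It also gave 94% of saturation at 1.0 h, noon as the best change, and 62% after spring. Its ground for the catalyst was “consistent with the stray impurity killing” some of it.

The flask gave 41.9%, 93.7% of saturation, noon as the best change, and 63.4% after spring.

    gas phase ⇌ dissolved gas, rate k1*(csat - [dissolved gas]) (kL = 0.00427 /s)
    starting material + dissolved gas + free catalyst → free catalyst + product (k = 116 /M²/s)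
    free catalyst + stray impurity → spent catalyst (k = 64.1 /M/s)
    starting material + protic impurity → quenched substrate (k = 0.0207 /M/s)
    free catalyst + product ⇌ idle complex, settled at all times (K = 7.38 /M)

At 2.00 h, free catalyst and idle complex made 80.0% of the catalyst charged, and spent catalyst held the other 20.0%. Noon gained 23 points against 22 points for spring, in part because the stray impurity takes a fixed amount of catalyst and the run is short. Without that loss of catalyst the flask held 48.0% instead of 41.9%, and a run of 20.0 h held 89.7%. Doubling the charge raised W to 180 µM, a factor of 2.25. A neighbour flask at 0.34 mol% has a W of 150 µM, which put it at 62.2%, and it held 59.9%.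

The numbers in the tables were generated by integration for an exercise; the scatter is artificial.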